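## Retrosynthetic overview

1. Target 17 ← acid unmasking (2 aryl MOM, 1 trityl) ← E-enal 16 ← Wittig two-carbon homologation of bis-benzodioxane aldehyde 15.
2. Key disconnection: both 1,4-dioxane rings of 15 are opened at once. Ring A is cut at its benzylic C–O bond (phenoxide/epoxide opening) and its aryl C–O bond (SNAr), ring B at its aryl C–O bond (Ullmann). This leads to cis-epoxy alcohol 11 and 4-fluoro-3-hydroxybenzaldehyde 12.
3. 11 ← Z-allylic alcohol 10 (Sharpless epoxidation) ← bromophenol 9 + trans-epoxide 5 (phenoxide opening with inversion).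
4. 5 ← caffeic acid (MOM, DIBAL, Sharpless epoxidation, trityl); 9 ← 2-bromo-4-iodophenol + propargyl alcohol (Sonogashira, Lindlar).
5. Ring order: no ring is closed before the single cascade, in which ring A (trans) and ring B (cis) form together. All four stereocentres come from two Sharpless epoxidations; the benzylic carbons are inverted on opening and the carbinol carbons are retained on ring closure.

Assumption: building blocks, intermediates and products are numbered; purchased reagents that only deliver a few atoms (MOMCl, TrCl, t-BuOOH, the Wittig ylide) are given by name and SMILES on the reagent line and are not numbered.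

## Route

Step 1
Reactants: 1 caffeic acid, (2E)-3-(3,4-dihydroxyphenyl)prop-2-enoic acid
Product: 2 methoxymethyl (2E)-3-[3,4-bis(methoxymethoxy)phenyl]prop-2-enoate
Conditions: MOMCl (4 equiv), i-Pr2NEt (5 equiv), CH2Cl2, 0 °C → rt
Reagents that add atoms: chloromethyl methyl ether (MOMCl), COCCl
Why: Williamson-type O-alkylation in which the carboxylate and both phenoxides are alkylated by the reactive α-chloro ether in one pot, leaving the E-alkene untouched and creating no stereocentre.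

Step 2
Reactants: 2 methoxymethyl (2E)-3-[3,4-bis(methoxymethoxy)phenyl]prop-2-enoate
Product: 3 (2E)-3-[3,4-bis(methoxymethoxy)phenyl]prop-2-en-1-ol
Conditions: DIBAL-H (4 equiv), CH2Cl2, −78 → 0 °C; Rochelle salt
Reagents that add atoms: none
Why: DIBAL-H 1,2-reduction of the conjugated ester gives the E-allylic alcohol cleanly at low temperature, the aryl MOM acetals being inert to hydride.

Step 3
Reactants: 3 (2E)-3-[3,4-bis(methoxymethoxy)phenyl]prop-2-en-1-ol
Product: 4 [(2S,3S)-3-[3,4-bis(methoxymethoxy)phenyl]oxiran-2-yl]methanol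
Conditions: Ti(Oi-Pr)4 (10 mol %), L-(+)-DIPT (14 mol %), t-BuOOH (2 equiv), 4 Å MS, CH2Cl2, −20 °C; basic work-up, Et3N-deactivated silica
Reagents that add atoms: tert-butyl hydroperoxide, CC(C)(C)OO
Why: Sharpless–Katsuki asymmetric epoxidation, in which the Ti/L-(+)-tartrate complex delivers oxygen to the enantioface of the E-allylic alcohol that gives the (2S,3S)-trans-epoxy alcohol (as for E-cinnamyl alcohols), setting both stereocentres of ring B, with sieves and a non-acidic work-up protecting the electron-rich benzylic epoxide.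

Step 4
Reactants: 4 [(2S,3S)-3-[3,4-bis(methoxymethoxy)phenyl]oxiran-2-yl]methanol
Product: 5 (2S,3S)-2-[3,4-bis(methoxymethoxy)phenyl]-3-[(triphenylmethoxy)methyl]oxirane
Conditions: TrCl (1.2 equiv), Et3N, DMAP (cat.), CH2Cl2, 0 °C → rt
Reagents that add atoms: trityl chloride, ClC(c1ccccc1)(c1ccccc1)c1ccccc1
Why: Base-buffered tritylation of the only free (primary) hydroxyl gives a non-migrating, base-stable, very acid-labile ether that blocks Payne rearrangement and later titanium chelation, the stereocentres being untouched.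

Step 5
Reactants: 6 2-bromo-4-iodophenol; 7 prop-2-yn-1-ol (propargyl alcohol)
Product: 8 3-(3-bromo-4-hydroxyphenyl)prop-2-yn-1-ol
Conditions: PdCl2(PPh3)2 (2 mol %), CuI (4 mol %), Et3N, THF, rt
Reagents that add atoms: none
Why: Sonogashira coupling is chemoselective for C–I over C–Br at room temperature, and the free phenol is tolerated because the alkyne sits para to it (no benzofuran closure).

Step 6
Reactants: 8 3-(3-bromo-4-hydroxyphenyl)prop-2-yn-1-ol
Product: 9 (2Z)-3-(3-bromo-4-hydroxyphenyl)prop-2-en-1-ol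
Conditions: H2 (1 atm), Lindlar catalyst, quinoline, EtOAc, rt
Reagents that add atoms: none
Why: Lindlar semi-hydrogenation adds H2 syn to the alkyne and so gives the Z-allylic alcohol without touching the aryl bromide.

Step 7
Reactants: 9 (2Z)-3-(3-bromo-4-hydroxyphenyl)prop-2-en-1-ol; 5 (2S,3S)-2-[3,4-bis(methoxymethoxy)phenyl]-3-[(triphenylmethoxy)methyl]oxirane
Product: 10 (1R,2S)-1-[3,4-bis(methoxymethoxy)phenyl]-1-{2-bromo-4-[(1Z)-3-hydroxyprop-1-en-1-yl]phenoxy}-3-(triphenylmethoxy)propan-2-ol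
Conditions: Cs2CO3 (0.3 equiv), DMF, 75 °C
Reagents that add atoms: none
Why: Base-mediated phenoxide opening of the epoxide, in which the caesium phenoxide attacks the aryl-activated benzylic oxirane carbon by SN2 (inversion, S → R) while the carbinol carbon keeps its S configuration, giving the erythro aryl ether needed for the cis ring B.

Step 8
Reactants: 10 (1R,2S)-1-[3,4-bis(methoxymethoxy)phenyl]-1-{2-bromo-4-[(1Z)-3-hydroxyprop-1-en-1-yl]phenoxy}-3-(triphenylmethoxy)propan-2-ol
Product: 11 [(2S,3R)-3-(3-bromo-4-{[(1R,2S)-1-[3,4-bis(methoxymethoxy)phenyl]-2-hydroxy-3-(triphenylmethoxy)propyl]oxy}phenyl)oxiran-2-yl]methanol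
Conditions: Ti(Oi-Pr)4 (1.2 equiv), L-(+)-DIPT (1.5 equiv), t-BuOOH (2.5 equiv), 4 Å MS, CH2Cl2, −20 °C; sat. aq. Na2SO4, Celite
Reagents that add atoms: tert-butyl hydroperoxide, CC(C)(C)OO
Why: Sharpless–Katsuki asymmetric epoxidation of the Z-allylic alcohol, where L-(+)-tartrate again selects the same enantioface at the carbinol-bearing alkene carbon and gives the (2S,3R)-cis-epoxy alcohol under reagent control (Z substrates are slower and less selective, but the minor isomer is a separable diastereomer), the remote secondary alcohol, Tr and MOM ethers and ArBr being inert.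

Step 9
Reactants: 11 [(2S,3R)-3-(3-bromo-4-{[(1R,2S)-1-[3,4-bis(methoxymethoxy)phenyl]-2-hydroxy-3-(triphenylmethoxy)propyl]oxy}phenyl)oxiran-2-yl]methanol; 12 4-fluoro-3-hydroxybenzaldehyde
Product: 15 (2S,3S)-3-{(2R,3S)-2-[3,4-bis(methoxymethoxy)phenyl]-3-[(triphenylmethoxy)methyl]-2,3-dihydro-1,4-benzodioxin-6-yl}-2-(hydroxymethyl)-2,3-dihydro-1,4-benzodioxine-6-carbaldehyde, via epoxide-opened fluoro diol 13 (not isolated), via ring-A-closed bromo alcohol 14 (not isolated)
Conditions: Cs2CO3 (4 equiv), CuI (20 mol %), 1,10-phenanthroline (40 mol %), 4 Å MS, degassed DMF (0.05 M), 70 °C then 110 °C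
Reagents that add atoms: none
Why: Proposed new method: a one-pot merger of three known elementary steps, namely SN2 opening of the aryl-activated benzylic epoxide carbon by the phenoxide of 12 (inversion, R → S; closest precedent phenoxide opening of 3-arylglycidols, with the phenol/phenoxide buffer suppressing Payne isomerisation), 6-exo intramolecular SNAr of the released secondary alkoxide on the fluoride para to the formyl group (carbinol carbon retained, S, giving the trans ring A), and Cu(I)/phenanthroline Ullmann-type intramolecular O-arylation of the other secondary carbinol by its ortho aryl bromide at the higher temperature (retained, S, giving the cis ring B); the closest known reaction type is the copper-catalysed tandem epoxide ring-opening/C–O coupling cyclisation of o-halophenols with epoxides.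

Step 10
Reactants: 15 (2S,3S)-3-{(2R,3S)-2-[3,4-bis(methoxymethoxy)phenyl]-3-[(triphenylmethoxy)methyl]-2,3-dihydro-1,4-benzodioxin-6-yl}-2-(hydroxymethyl)-2,3-dihydro-1,4-benzodioxine-6-carbaldehyde
Product: 16 (2E)-3-[(2S,3S)-3-{(2R,3S)-2-[3,4-bis(methoxymethoxy)phenyl]-3-[(triphenylmethoxy)methyl]-2,3-dihydro-1,4-benzodioxin-6-yl}-2-(hydroxymethyl)-2,3-dihydro-1,4-benzodioxin-6-yl]prop-2-enal
Conditions: Ph3P=CHCHO (1.5 equiv), toluene, 80 °C
Reagents that add atoms: (triphenylphosphoranylidene)acetaldehyde, O=CC=P(c1ccccc1)(c1ccccc1)c1ccccc1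
Why: Wittig olefination with the formyl-stabilised ylide is E-selective and reacts with the aromatic aldehyde faster than with the conjugated product aldehyde, while the free primary alcohol, the acetals and the trityl ether are inert.

Step 11
Reactants: 16 (2E)-3-[(2S,3S)-3-{(2R,3S)-2-[3,4-bis(methoxymethoxy)phenyl]-3-[(triphenylmethoxy)methyl]-2,3-dihydro-1,4-benzodioxin-6-yl}-2-(hydroxymethyl)-2,3-dihydro-1,4-benzodioxin-6-yl]prop-2-enal
Product: 17 (2E)-3-[(2S,3S)-3-[(2R,3S)-2-(3,4-dihydroxyphenyl)-3-(hydroxymethyl)-2,3-dihydro-1,4-benzodioxin-6-yl]-2-(hydroxymethyl)-2,3-dihydro-1,4-benzodioxin-6-yl]prop-2-enal (target; ring A trans, ring B cis)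
Conditions: 3 M aq. HCl–THF (1:3), 25–35 °C, N2
Reagents that add atoms: none
Why: Mild acid hydrolysis cleaves the two aryl MOM acetals and the trityl ether (all cation-stabilised leaving groups) near room temperature, conditions chosen to be too mild to ionise the benzylic C–O bonds of the dioxane rings or to damage the enal, so all four stereocentres are kept.

## Compound list

1 | caffeic acid, (2E)-3-(3,4-dihydroxyphenyl)prop-2-enoic acid | OC(=O)/C=C/c1ccc(O)c(O)c1 | starting material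
2 | methoxymethyl (2E)-3-[3,4-bis(methoxymethoxy)phenyl]prop-2-enoate | COCOC(=O)/C=C/c1ccc(OCOC)c(OCOC)c1 | intermediate
3 | (2E)-3-[3,4-bis(methoxymethoxy)phenyl]prop-2-en-1-ol | OC/C=C/c1ccc(OCOC)c(OCOC)c1 | intermediate
4 | [(2S,3S)-3-[3,4-bis(methoxymethoxy)phenyl]oxiran-2-yl]methanol | COCOc1ccc(cc1OCOC)[C@H]1[C@@H](O1)CO | intermediate
5 | (2S,3S)-2-[3,4-bis(methoxymethoxy)phenyl]-3-[(triphenylmethoxy)methyl]oxirane | COCOc1ccc(cc1OCOC)[C@H]1[C@@H](O1)COC(c1ccccc1)(c1ccccc1)c1ccccc1 | intermediate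
6 | 2-bromo-4-iodophenol | Oc1ccc(I)cc1Br | starting material
7 | prop-2-yn-1-ol (propargyl alcohol) | OCC#C | starting material
8 | 3-(3-bromo-4-hydroxyphenyl)prop-2-yn-1-ol | OCC#Cc1ccc(O)c(Br)c1 | intermediate
9 | (2Z)-3-(3-bromo-4-hydroxyphenyl)prop-2-en-1-ol | OC/C=C\c1ccc(O)c(Br)c1 | intermediate
10 | (1R,2S)-1-[3,4-bis(methoxymethoxy)phenyl]-1-{2-bromo-4-[(1Z)-3-hydroxyprop-1-en-1-yl]phenoxy}-3-(triphenylmethoxy)propan-2-ol | O[C@@H](COC(c1ccccc1)(c1ccccc1)c1ccccc1)[C@@H](c1ccc(OCOC)c(OCOC)c1)Oc1ccc(/C=C\CO)cc1Br | intermediate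
11 | [(2S,3R)-3-(3-bromo-4-{[(1R,2S)-1-[3,4-bis(methoxymethoxy)phenyl]-2-hydroxy-3-(triphenylmethoxy)propyl]oxy}phenyl)oxiran-2-yl]methanol | O[C@@H](COC(c1ccccc1)(c1ccccc1)c1ccccc1)[C@@H](c1ccc(OCOC)c(OCOC)c1)Oc1ccc(cc1Br)[C@@H]1[C@@H](O1)CO | intermediate
12 | 4-fluoro-3-hydroxybenzaldehyde | O=Cc1ccc(F)c(O)c1 | starting material
13 | 3-{[(1S,2S)-1-(3-bromo-4-{[(1R,2S)-1-[3,4-bis(methoxymethoxy)phenyl]-2-hydroxy-3-(triphenylmethoxy)propyl]oxy}phenyl)-2,3-dihydroxypropyl]oxy}-4-fluorobenzaldehyde | O=Cc1ccc(F)c(c1)O[C@@H](c1ccc(O[C@H](c2ccc(OCOC)c(OCOC)c2)[C@@H](O)COC(c2ccccc2)(c2ccccc2)c2ccccc2)c(Br)c1)[C@H](CO)O | intermediate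
14 | (2S,3S)-3-(3-bromo-4-{[(1R,2S)-1-[3,4-bis(methoxymethoxy)phenyl]-2-hydroxy-3-(triphenylmethoxy)propyl]oxy}phenyl)-2-(hydroxymethyl)-2,3-dihydro-1,4-benzodioxine-6-carbaldehyde | O=Cc1ccc2c(c1)O[C@@H](c1ccc(O[C@H](c3ccc(OCOC)c(OCOC)c3)[C@@H](O)COC(c3ccccc3)(c3ccccc3)c3ccccc3)c(Br)c1)[C@H](CO)O2 | intermediate
15 | (2S,3S)-3-{(2R,3S)-2-[3,4-bis(methoxymethoxy)phenyl]-3-[(triphenylmethoxy)methyl]-2,3-dihydro-1,4-benzodioxin-6-yl}-2-(hydroxymethyl)-2,3-dihydro-1,4-benzodioxine-6-carbaldehyde | O=Cc1ccc2c(c1)O[C@@H](c1ccc3c(c1)O[C@@H](COC(c4ccccc4)(c4ccccc4)c4ccccc4)[C@@H](c1ccc(OCOC)c(OCOC)c1)O3)[C@H](CO)O2 | intermediate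
16 | (2E)-3-[(2S,3S)-3-{(2R,3S)-2-[3,4-bis(methoxymethoxy)phenyl]-3-[(triphenylmethoxy)methyl]-2,3-dihydro-1,4-benzodioxin-6-yl}-2-(hydroxymethyl)-2,3-dihydro-1,4-benzodioxin-6-yl]prop-2-enal | O=C/C=C/c1ccc2c(c1)O[C@@H](c1ccc3c(c1)O[C@@H](COC(c4ccccc4)(c4ccccc4)c4ccccc4)[C@@H](c1ccc(OCOC)c(OCOC)c1)O3)[C@H](CO)O2 | intermediate
17 | (2E)-3-[(2S,3S)-3-[(2R,3S)-2-(3,4-dihydroxyphenyl)-3-(hydroxymethyl)-2,3-dihydro-1,4-benzodioxin-6-yl]-2-(hydroxymethyl)-2,3-dihydro-1,4-benzodioxin-6-yl]prop-2-enal | O=C/C=C/c1ccc2c(c1)O[C@@H](c1ccc3c(c1)O[C@@H](CO)[C@@H](c1ccc(O)c(O)c1)O3)[C@H](CO)O2 | target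

## Step count and risks

Total step count: 11. Longest linear sequence: 9 steps (steps 1–4, then 7–11); steps 5–6 form the second branch.

The three steps most likely to fail are step 9, step 8 and step 11.

Step 9 is a three-event cascade. It can be derailed by Payne isomerisation of 11 followed by attack at the terminal carbon, by copper-mediated diaryl ether formation from the phenoxide of 12, or by loss of the aldehyde at 110 °C. The fallback sets out from 10 and closes the rings one after the other, coming back at 15. Copper-catalysed intramolecular O-arylation of 10 (CuI, 1,10-phenanthroline, Cs2CO3, toluene, 110 °C, with no epoxide or aldehyde present yet) gives (2Z)-3-{(2R,3S)-2-[3,4-bis(methoxymethoxy)phenyl]-3-[(triphenylmethoxy)methyl]-2,3-dihydro-1,4-benzodioxin-6-yl}prop-2-en-1-ol F1. Titanium/L-(+)-DIPT/t-BuOOH epoxidation then gives [(2S,3R)-3-{(2R,3S)-2-[3,4-bis(methoxymethoxy)phenyl]-3-[(triphenylmethoxy)methyl]-2,3-dihydro-1,4-benzodioxin-6-yl}oxiran-2-yl]methanol F2. F2 and 12 with Cs2CO3 in DMF at 70 °C, without copper, give 3-{[(1S,2S)-1-{(2R,3S)-2-[3,4-bis(methoxymethoxy)phenyl]-3-[(triphenylmethoxy)methyl]-2,3-dihydro-1,4-benzodioxin-6-yl}-2,3-dihydroxypropyl]oxy}-4-fluorobenzaldehyde F3, which closes ring A by SNAr in the same flask to give 15.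

Step 8 uses a Z-allylic alcohol, the slowest and least selective substrate class for the titanium–tartrate system, and the cis-aryl epoxide is acid-labile. The fallback sets out from 10 and comes back at 11 by a non-directed, reagent-controlled epoxidation: a carbohydrate-derived chiral ketone with Oxone at pH 10–10.5 (chiral dioxirane, Shi type, ketone enantiomer chosen for the (2S,3R) epoxide). This reads the cis-aryl olefin itself instead of the titanium-bound allylic alkoxide and keeps the medium basic throughout. It makes no new compound (F0).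

Step 11 frees the catechol under Brønsted acid. Once free, the para-hydroxybenzylic C–O bond of the cis ring can ionise and re-close to the more stable trans ring, and the enal can be attacked. The fallback sets out from 16 and comes back at 17 in two milder stages. Aqueous 80 % AcOH at rt removes only the trityl group and gives (2E)-3-[(2S,3S)-3-{(2R,3S)-2-[3,4-bis(methoxymethoxy)phenyl]-3-(hydroxymethyl)-2,3-dihydro-1,4-benzodioxin-6-yl}-2-(hydroxymethyl)-2,3-dihydro-1,4-benzodioxin-6-yl]prop-2-enal F4. Me3SiOTf/2,2′-bipyridyl in CH2Cl2 at 0 °C then converts the two aryl MOM acetals into aryl silyl ethers under buffered, non-protic conditions, and a neutral aqueous methanol work-up releases 17.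

## Further compounds

F1 | step 9 | (2Z)-3-{(2R,3S)-2-[3,4-bis(methoxymethoxy)phenyl]-3-[(triphenylmethoxy)methyl]-2,3-dihydro-1,4-benzodioxin-6-yl}prop-2-en-1-ol | OC/C=C\c1ccc2c(c1)O[C@@H](COC(c3ccccc3)(c3ccccc3)c3ccccc3)[C@@H](c1ccc(OCOC)c(OCOC)c1)O2
F2 | step 9 | [(2S,3R)-3-{(2R,3S)-2-[3,4-bis(methoxymethoxy)phenyl]-3-[(triphenylmethoxy)methyl]-2,3-dihydro-1,4-benzodioxin-6-yl}oxiran-2-yl]methanol | OC[C@@H]1O[C@@H]1c1ccc2c(c1)O[C@@H](COC(c3ccccc3)(c3ccccc3)c3ccccc3)[C@@H](c1ccc(OCOC)c(OCOC)c1)O2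
F3 | step 9 | 3-{[(1S,2S)-1-{(2R,3S)-2-[3,4-bis(methoxymethoxy)phenyl]-3-[(triphenylmethoxy)methyl]-2,3-dihydro-1,4-benzodioxin-6-yl}-2,3-dihydroxypropyl]oxy}-4-fluorobenzaldehyde | O=Cc1ccc(F)c(c1)O[C@@H](c1ccc2c(c1)O[C@@H](COC(c3ccccc3)(c3ccccc3)c3ccccc3)[C@@H](c1ccc(OCOC)c(OCOC)c1)O2)[C@H](CO)O
F0 | step 8 | none | none
F4 | step 11 | (2E)-3-[(2S,3S)-3-{(2R,3S)-2-[3,4-bis(methoxymethoxy)phenyl]-3-(hydroxymethyl)-2,3-dihydro-1,4-benzodioxin-6-yl}-2-(hydroxymethyl)-2,3-dihydro-1,4-benzodioxin-6-yl]prop-2-enal | O=C/C=C/c1ccc2c(c1)O[C@@H](c1ccc3c(c1)O[C@@H](CO)[C@@H](c1ccc(OCOC)c(OCOC)c1)O3)[C@H](CO)O2
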